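The route rests on cutting ring A at two adjacent carbons: the C1'–C1 bond to the heptanone chain and the C2'–O bond of the hindered phenol. One flask makes both: a C1'≡C2' aryne, generated from a TIPS-protected 4-fluoroguaiacol by lithiation and loss of fluoride, takes up an alkylmagnesium reagent at C1', and the C2' arylmagnesium that results is borylated and oxidised to the phenol. The feature exploited is the contiguous C1' alkyl, C2' hydroxyl, C3' methoxy array of ring A, whose C3' oxygen polarises the aryne and fixes the regiochemistry. The Grignard partner carries C1–C7, ring B and the C3 ketone masked as a 5,5-dimethyl-1,3-dioxane.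

Key step: step 6

Numbering: the heptane chain runs from C1 (bonded to C1' of ring A) to C7 (bonded to ring B, the 4-methoxyphenyl ring), with the ketone at C3; ring A carries OH at C2' and C4' and OMe at C3'. The target has no stereocentre.

Assumption: after the alkylmagnesium reagent is added at −78 °C, the 2-fluoroaryl metal species (lithium or mixed lithium–magnesium) should lose metal fluoride only on warming, so the aryne forms in the presence of surplus alkylmagnesium. The ketone is carried as the 5,5-dimethyl-1,3-dioxane because this ketal type gives thermally robust β-magnesiated reagents.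

Step 1
Reactants: 1 5-(4-methoxyphenyl)pentanoic acid
Product: 3 N-methoxy-5-(4-methoxyphenyl)-N-methylpentanamide, via acyl imidazole 2 (not isolated)
Conditions: CDI, CH2Cl2, rt; then MeNH(OMe)·HCl, rt
Reagents that add atoms: N,O-dimethylhydroxylamine hydrochloride, CNOC.Cl
Why: Activation of the acid as acyl imidazole 2 and aminolysis by N,O-dimethylhydroxylamine (Weinreb amide formation) is routine acyl substitution on an unhindered aliphatic acid, with the anisole ring as a spectator.

Step 2
Reactants: 3 N-methoxy-5-(4-methoxyphenyl)-N-methylpentanamide; 4 vinylmagnesium bromide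
Product: 6 7-(4-methoxyphenyl)hept-1-en-3-one, via magnesium hemiaminal chelate 5 (not isolated)
Conditions: THF, 0 °C; inverse quench into cold 2 M HCl
Reagents that add atoms: none
Why: Weinreb ketone synthesis, in which the vinyl Grignard reagent adds once to give the five-membered magnesium chelate 5 that collapses only in the cold acidic inverse quench, where the released hydroxylamine is protonated at once and cannot add to the enone.

Step 3
Reactants: 6 7-(4-methoxyphenyl)hept-1-en-3-one; 7 2,2-dimethylpropane-1,3-diol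
Product: 9 2-(2-bromoethyl)-2-[4-(4-methoxyphenyl)butyl]-5,5-dimethyl-1,3-dioxane, via bromo ketone 8 (not isolated)
Conditions: HBr (g), CH2Cl2, 0 °C; then 7, HC(OEt)3, TsOH·H2O (cat.), rt
Reagents that add atoms: hydrogen bromide, Br
Why: Conjugate hydrobromination of the enone gives β-bromo ketone 8, and acid-catalysed ketalisation with the gem-dimethyl diol (orthoformate as water scavenger) masks the carbonyl before HBr can be lost again, which is the standard preparation of 2-(2-bromoethyl)-1,3-dioxanes from vinyl ketones and should leave the aryl methyl ether intact at 0 °C to rt.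

Step 4
Reactants: 9 2-(2-bromoethyl)-2-[4-(4-methoxyphenyl)butyl]-5,5-dimethyl-1,3-dioxane
Product: 10 (2-{2-[4-(4-methoxyphenyl)butyl]-5,5-dimethyl-1,3-dioxan-2-yl}ethyl)magnesium bromide (THF solution, titrated, used directly)
Conditions: Mg turnings (I2-activated), THF, 25–35 °C
Reagents that add atoms: magnesium, [Mg]
Why: Grignard formation by insertion of magnesium into the primary C–Br bond, with the six-membered 5,5-dimethyl-1,3-dioxane chosen because such ketals resist γ-elimination of the β-magnesiated reagent to a cyclopropyl ether.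

Step 5
Reactants: 11 4-fluoro-2-methoxyphenol
Product: 12 (4-fluoro-2-methoxyphenoxy)tri(propan-2-yl)silane
Conditions: TIPSCl, imidazole, DMF, rt
Reagents that add atoms: chlorotri(propan-2-yl)silane, CC(C)[Si](Cl)(C(C)C)C(C)C
Why: Imidazole-mediated O-silylation of a phenol, giving a bulky TIPS ether that is inert to alkyllithium and Grignard reagents, does not direct ortho-metalation, and leaves the hydrogen between F and OMe as the only strongly acidified ring position.

Step 6
Reactants: 12 (4-fluoro-2-methoxyphenoxy)tri(propan-2-yl)silane; 10 (2-{2-[4-(4-methoxyphenyl)butyl]-5,5-dimethyl-1,3-dioxan-2-yl}ethyl)magnesium bromide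
Product: 17 6-(2-{2-[4-(4-methoxyphenyl)butyl]-5,5-dimethyl-1,3-dioxan-2-yl}ethyl)-2-methoxy-3-[(triisopropylsilyl)oxy]phenol, via aryllithium 13 (not isolated), via aryne 14 (not isolated), via arylmagnesium bromide 15 (not isolated), via dimethyl arylboronate 16 (not isolated)
Conditions: 12, s-BuLi (1.0 equiv), THF, −78 °C; then 10 (2.2 equiv), −78 °C → rt → 45 °C; then B(OMe)3, −78 °C → rt; then 30% aq H2O2, aq NaHCO3, 0 °C → rt
Reagents that add atoms: hydrogen peroxide, OO
Why: s-BuLi should remove the most acidic ring proton of 12, the one between fluorine and the methoxy group, to give 13, which persists at −78 °C and loses fluoride on warming to the C1'≡C2' aryne 14 only after surplus 10 is present. The closest known reaction type is carbomagnesiation of 3-alkoxybenzynes generated from 3-haloanisoles with electrophilic interception of the ortho-arylmagnesium, here joined to the standard borate/peroxide conversion of an arylmagnesium into a phenol. No ring is closed and no stereocentre is created. The selectivity needed is regiochemical: carbon must add at C1' and not at C2', and the σ-withdrawing C3' methoxy group secures this by distorting the aryne so that C1' is the electrophilic terminus and by stabilising and chelating the carbanion that develops at C2'. An excess of 10 over 14 should outcompete addition of 13 or 15 to the aryne, the hindered TIPS ether cannot migrate to C2', and the ketal is inert to every organometallic present. B(OMe)3 converts 15 into boronate 16, whose aryl group migrates from boron to oxygen under bicarbonate-buffered H2O2, conditions that should spare both the silyl ether and the ketal.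

Step 7
Reactants: 17 6-(2-{2-[4-(4-methoxyphenyl)butyl]-5,5-dimethyl-1,3-dioxan-2-yl}ethyl)-2-methoxy-3-[(triisopropylsilyl)oxy]phenol
Product: 19 1-(2,4-dihydroxy-3-methoxyphenyl)-7-(4-methoxyphenyl)heptan-3-one, via ketal bisphenol 18 (not isolated)
Conditions: Bu4NF, THF, 0 °C (argon); then 2 M aq HCl, THF, rt to 40 °C
Reagents that add atoms: water, O
Why: Fluoride-induced desilylation of the aryl silyl ether followed by acid-catalysed ketal hydrolysis through an oxocarbenium ion, run in alcohol-free aqueous THF so that any chroman hemiketal formed by the C2' hydroxyl reverts to the open C3 ketone instead of being trapped as a mixed ketal.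

Compound list
1 | 5-(4-methoxyphenyl)pentanoic acid | COc1ccc(CCCCC(=O)O)cc1 | starting material
2 | 1-(1H-imidazol-1-yl)-5-(4-methoxyphenyl)pentan-1-one (acyl imidazole) | COc1ccc(CCCCC(=O)n2ccnc2)cc1 | intermediate (not isolated)
3 | N-methoxy-5-(4-methoxyphenyl)-N-methylpentanamide | COc1ccc(CCCCC(=O)N(C)OC)cc1 | intermediate
4 | vinylmagnesium bromide | C=C[Mg]Br | starting material
5 | racemic bromomagnesium 3-[methoxy(methyl)amino]-7-(4-methoxyphenyl)hept-1-en-3-olate (chelated tetrahedral adduct) | COc1ccc(CCCCC(O[Mg]Br)(C=C)N(C)OC)cc1 | intermediate (not isolated)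
6 | 7-(4-methoxyphenyl)hept-1-en-3-one | COc1ccc(CCCCC(=O)C=C)cc1 | intermediate
7 | 2,2-dimethylpropane-1,3-diol | CC(C)(CO)CO | starting material
8 | 1-bromo-7-(4-methoxyphenyl)heptan-3-one | COc1ccc(CCCCC(=O)CCBr)cc1 | intermediate (not isolated)
9 | 2-(2-bromoethyl)-2-[4-(4-methoxyphenyl)butyl]-5,5-dimethyl-1,3-dioxane | COc1ccc(CCCCC2(CCBr)OCC(C)(C)CO2)cc1 | intermediate
10 | (2-{2-[4-(4-methoxyphenyl)butyl]-5,5-dimethyl-1,3-dioxan-2-yl}ethyl)magnesium bromide | COc1ccc(CCCCC2(CC[Mg]Br)OCC(C)(C)CO2)cc1 | intermediate
11 | 4-fluoro-2-methoxyphenol | COc1cc(F)ccc1O | starting material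
12 | (4-fluoro-2-methoxyphenoxy)tri(propan-2-yl)silane | COc1cc(F)ccc1O[Si](C(C)C)(C(C)C)C(C)C | intermediate
13 | {6-fluoro-2-methoxy-3-[(triisopropylsilyl)oxy]phenyl}lithium | COc1c([Li])c(F)ccc1O[Si](C(C)C)(C(C)C)C(C)C | intermediate (not isolated)
14 | 3-methoxy-4-[(triisopropylsilyl)oxy]benzyne (1,2-didehydrobenzene) | COC1=C(O[Si](C(C)C)(C(C)C)C(C)C)C=CC#C1 | intermediate (not isolated)
15 | {6-(2-{2-[4-(4-methoxyphenyl)butyl]-5,5-dimethyl-1,3-dioxan-2-yl}ethyl)-2-methoxy-3-[(triisopropylsilyl)oxy]phenyl}magnesium bromide | COc1c([Mg]Br)c(CCC2(CCCCc3ccc(OC)cc3)OCC(C)(C)CO2)ccc1O[Si](C(C)C)(C(C)C)C(C)C | intermediate (not isolated)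
16 | dimethyl {6-(2-{2-[4-(4-methoxyphenyl)butyl]-5,5-dimethyl-1,3-dioxan-2-yl}ethyl)-2-methoxy-3-[(triisopropylsilyl)oxy]phenyl}boronate | COc1c(B(OC)OC)c(CCC2(CCCCc3ccc(OC)cc3)OCC(C)(C)CO2)ccc1O[Si](C(C)C)(C(C)C)C(C)C | intermediate (not isolated)
17 | 6-(2-{2-[4-(4-methoxyphenyl)butyl]-5,5-dimethyl-1,3-dioxan-2-yl}ethyl)-2-methoxy-3-[(triisopropylsilyl)oxy]phenol | COc1c(O)c(CCC2(CCCCc3ccc(OC)cc3)OCC(C)(C)CO2)ccc1O[Si](C(C)C)(C(C)C)C(C)C | intermediate
18 | 4-(2-{2-[4-(4-methoxyphenyl)butyl]-5,5-dimethyl-1,3-dioxan-2-yl}ethyl)-2-methoxybenzene-1,3-diol | COc1c(O)c(CCC2(CCCCc3ccc(OC)cc3)OCC(C)(C)CO2)ccc1O | intermediate (not isolated)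
19 | 1-(2,4-dihydroxy-3-methoxyphenyl)-7-(4-methoxyphenyl)heptan-3-one (CNP0165192.0) | COc1ccc(CCCCC(=O)CCc2ccc(O)c(OC)c2O)cc1 | target

Total step count: 7. Longest linear sequence: 6 steps (steps 1, 2, 3, 4, 6 and 7); step 5 is a one-step branch.

Steps most likely to fail

1. Step 6. The aryne may be intercepted inefficiently: β-hydride transfer from the alkylmagnesium reagent can reduce it, the aryl metals 13 and 15 can add to it, or the lithiation may not be fully regioselective. Surplus 10 is destroyed in the oxidative work-up and removed by chromatography. The fallback sets out from 10 and comes back to the route at 18, using only established cross-coupling chemistry. Purchased 2-methoxybenzene-1,3-diol F1 would be dibenzylated (BnBr, K2CO3, DMF) to 1,3-bis(benzyloxy)-2-methoxybenzene F2. Bromination with NBS in MeCN at 0 °C should occur at the position ortho to one benzyloxy group and para to the other, giving 1,3-bis(benzyloxy)-4-bromo-2-methoxybenzene F3. Transmetalation of 10 with ZnCl2 in THF would give chloro(2-{2-[4-(4-methoxyphenyl)butyl]-5,5-dimethyl-1,3-dioxan-2-yl}ethyl)zinc F4. Negishi coupling of F4 with F3 (Pd(OAc)2, SPhos, THF, 50 °C) would form the C1'–C1 bond in 2-{2-[2,4-bis(benzyloxy)-3-methoxyphenyl]ethyl}-2-[4-(4-methoxyphenyl)butyl]-5,5-dimethyl-1,3-dioxane F5. Hydrogenolysis (H2, Pd/C, EtOAc) would then give 18, which is hydrolysed to 19 with aqueous HCl in THF as in the second half of step 7.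

2. Step 3. The hydrobromination may reverse during the slower ketalisation of the dialkyl ketone, with loss of HBr regenerating the enone and leading to incomplete conversion and oligomers. The fallback sets out from 3 and comes back at 9, avoiding both the enone and HBr. Acylation of the lithium enolate of ethyl acetate (LiN(i-Pr)2, EtOAc, THF, −78 °C) by 3 would give ethyl 7-(4-methoxyphenyl)-3-oxoheptanoate F6. Ketalisation with 7 (TsOH·H2O cat., toluene, Dean–Stark) would give ethyl 2-{2-[4-(4-methoxyphenyl)butyl]-5,5-dimethyl-1,3-dioxan-2-yl}acetate F7. Reduction with LiAlH4 in THF at 0 °C would give 2-{2-[4-(4-methoxyphenyl)butyl]-5,5-dimethyl-1,3-dioxan-2-yl}ethan-1-ol F8, and Appel bromination (CBr4, PPh3, imidazole, CH2Cl2, 0 °C) would deliver 9.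

3. Step 2. The liberated hydroxylamine may add to the enone during the quench, or the vinyl ketone may polymerise on concentration. The fallback sets out from 3 and comes back at 6, removing the amine before the enone exists. Reduction of 3 with i-Bu2AlH (THF, −78 °C) would give 5-(4-methoxyphenyl)pentanal F9. Addition of 4 (THF, −78 °C) would give rac-7-(4-methoxyphenyl)hept-1-en-3-ol F10, and oxidation with Dess–Martin periodinane (NaHCO3, CH2Cl2, 0 °C) would give 6, to be used at once in step 3.

Further compounds
F1 | step 6 | 2-methoxybenzene-1,3-diol (purchased) | COc1c(O)cccc1O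
F2 | step 6 | 1,3-bis(benzyloxy)-2-methoxybenzene | COc1c(OCc2ccccc2)cccc1OCc1ccccc1
F3 | step 6 | 1,3-bis(benzyloxy)-4-bromo-2-methoxybenzene | COc1c(OCc2ccccc2)ccc(Br)c1OCc1ccccc1
F4 | step 6 | chloro(2-{2-[4-(4-methoxyphenyl)butyl]-5,5-dimethyl-1,3-dioxan-2-yl}ethyl)zinc | COc1ccc(CCCCC2(CC[Zn]Cl)OCC(C)(C)CO2)cc1
F5 | step 6 | 2-{2-[2,4-bis(benzyloxy)-3-methoxyphenyl]ethyl}-2-[4-(4-methoxyphenyl)butyl]-5,5-dimethyl-1,3-dioxane | COc1ccc(CCCCC2(CCc3ccc(OCc4ccccc4)c(OC)c3OCc5ccccc5)OCC(C)(C)CO2)cc1
F6 | step 3 | ethyl 7-(4-methoxyphenyl)-3-oxoheptanoate | CCOC(=O)CC(=O)CCCCc1ccc(OC)cc1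
F7 | step 3 | ethyl 2-{2-[4-(4-methoxyphenyl)butyl]-5,5-dimethyl-1,3-dioxan-2-yl}acetate | CCOC(=O)CC1(CCCCc2ccc(OC)cc2)OCC(C)(C)CO1
F8 | step 3 | 2-{2-[4-(4-methoxyphenyl)butyl]-5,5-dimethyl-1,3-dioxan-2-yl}ethan-1-ol | OCCC1(CCCCc2ccc(OC)cc2)OCC(C)(C)CO1
F9 | step 2 | 5-(4-methoxyphenyl)pentanal | COc1ccc(CCCCC=O)cc1
F10 | step 2 | rac-7-(4-methoxyphenyl)hept-1-en-3-ol | COc1ccc(CCCCC(O)C=C)cc1
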